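**Strategy.** The disconnection cuts through the phloroglucinol ring, not the bond between arene and benzylic carbon. In step 17 a triisopropylsiloxyalkyne that already carries the whole bis-ketal terpenoid core meets the vinylketene from 3-ethoxycyclobutenone; one operation forms two C–C bonds and closes the benzene ring. The feature exploited is the aryl ipso carbon on the neopentyl-type benzylic CH (isobutyl-bearing, next to the quaternary cyclopentane carbon), flanked by two oxygenated ring carbons with the third oxygen para: alkyne carbons become C-alkyl and C–OSi, the ketene carbon C–OH. The precursor comes from (+)-2-carene via Claisen rearrangement, desymmetrising hydroacylation, auxiliary-controlled alkylation and ynolate formation.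

Key step: step 17

**Remarks (assumptions).** Numbering used below: cyclopentanone C1 = carbonyl carbon, C2 = carbon bearing the cyclopropane, C3 = quaternary carbon bearing the methyl group; the carbon that later carries the arene is called the benzylic carbon.
- C2 is α to the ketone and is left uncontrolled on purpose: all compounds from 8 to 34 that contain C2 are drawn with the target configuration there but are expected as pairs of C2 epimers, which converge in step 18.
- In step 6 the ligand has to select the vinyl group that gives the drawn C3 configuration; the enantiomer that does so is not assigned in advance.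
- The alkene geometry of 5 and 6 is lost when C3 becomes quaternary in step 5, so an E/Z mixture serves as well as the (E)-isomer drawn.
- The ethoxy group is kept because ethoxyacetylene is the commercial ynol ether; it is removed only after both formyl groups flank it, when chelation makes the cleavage mild.

## Route

Step 1
Reactants: 1 (+)-2-carene
Product: 2 keto aldehyde
Conditions: O3, CH2Cl2–MeOH, −78 °C; then Me2S, −78 → 20 °C
Reagents that add atoms: ozone, O=[O+][O-]
Why: Ozonolysis with reductive work-up should cleave the only C=C bond to the methyl ketone and the aldehyde, leaving the two cis-cyclopropane stereocentres of carene untouched (neutral work-up avoids epimerisation next to the aldehyde).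

Step 2
Reactants: 2 keto aldehyde
Product: 3 iodovinyl ketone
Conditions: CHI3, CrCl2, THF, 0 °C
Reagents that add atoms: iodoform, IC(I)I
Why: Takai olefination: the geminal dichromium reagent adds to aldehydes far faster than to ketones and should give the (E)-vinyl iodide, the added CH being the later ketone carbon C1.

Step 3
Reactants: 3 iodovinyl ketone
Product: 4 iodovinyl dioxolane
Conditions: ethylene glycol, PPTS (cat.), benzene, reflux, Dean–Stark
Reagents that add atoms: ethylene glycol, OCCO
Why: Acid-catalysed ketalisation with azeotropic removal of water masks the methyl ketone before the basic copper step; the weak acid should not protonate the vinylcyclopropane.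

Step 4
Reactants: 5 (E)-3-methylpent-2-en-4-yn-1-ol
Product: 6 (E)-3-methylpenta-2,4-dien-1-ol
Conditions: H2 (1 atm), Lindlar catalyst, quinoline, EtOAc, 20 °C
Reagents that add atoms: none
Why: Lindlar semihydrogenation of the terminal alkyne on poisoned palladium should stop at the conjugated diene.

Step 5
Reactants: 4 iodovinyl dioxolane; 6 (E)-3-methylpenta-2,4-dien-1-ol
Product: 8 divinyl aldehyde, via dienyl vinyl ether 7 (not isolated)
Conditions: CuI (10 mol %), 3,4,7,8-tetramethyl-1,10-phenanthroline (20 mol %), Cs2CO3, toluene, 80 °C; then 120 °C (not higher)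
Reagents that add atoms: none
Why: Ullmann-type copper-catalysed C–O coupling of the vinyl iodide with the allylic alcohol (retention of geometry) followed by thermal Claisen rearrangement should form the C2–C3 bond; the new quaternary C3 carries two vinyl groups and is not yet stereogenic, while C2 arises without control and is corrected in step 18.

Step 6
Reactants: 8 divinyl aldehyde
Product: 9 vinyl cyclopentanone
Conditions: the appropriate enantiomer of [Rh(nbd)(BINAP)]BF4 (5 mol %, activated with H2), CH2Cl2, 25 °C
Reagents that add atoms: none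
Why: Intramolecular rhodium-catalysed hydroacylation of a 3,3-divinyl 4-pentenal (oxidative addition of the aldehyde C–H bond, hydrometallation of one vinyl group, reductive elimination) should close the cyclopentanone, the chiral bisphosphine choosing between the two vinyl groups and so setting the quaternary C3.

Step 7
Reactants: 9 vinyl cyclopentanone
Product: 10 vinyl bis-dioxolane
Conditions: (TMSOCH2)2, TMSOTf (cat.), CH2Cl2, −78 → −20 °C
Reagents that add atoms: 1,2-bis(trimethylsilyloxy)ethane, C[Si](C)(C)OCCO[Si](C)(C)C
Why: Noyori ketalisation: catalytic TMSOTf transfers the glycol unit from its bis-silyl ether to the hindered ketone at low temperature, where the cyclopropane and the first dioxolane should not be disturbed.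

Step 8
Reactants: 10 vinyl bis-dioxolane
Product: 12 primary alcohol, via B-alkyl-9-BBN adduct 11 (not isolated)
Conditions: 9-BBN, THF, 0 → 50 °C; then NaOH, H2O2, 0 → 20 °C
Reagents that add atoms: hydrogen peroxide, OO
Why: Hydroboration with the bulky borane should place boron on the terminal carbon of the neopentyl-type vinyl group (anti-Markovnikov), and alkaline peroxide replaces boron by oxygen; both ketones are masked.

Step 9
Reactants: 12 primary alcohol
Product: 14 carboxylic acid, via aldehyde 13 (not isolated)
Conditions: TEMPO (cat.), NaOCl (cat.), NaClO2, MeCN–phosphate buffer (pH 6.7), 35 °C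
Reagents that add atoms: sodium chlorite, [Na+].[O-]Cl=O
Why: TEMPO-catalysed oxidation to the aldehyde and chlorite (Pinnick-type) oxidation to the acid proceed at pH 6.7, which the dioxolanes and the cyclopropane should tolerate.

Step 10
Reactants: 14 carboxylic acid; 15 (S)-4-benzyloxazolidin-2-one
Product: 17 N-acyl oxazolidinone, via mixed pivalic anhydride 16 (not isolated)
Conditions: PivCl, Et3N, THF, −20 °C; then 15, LiCl, 20 °C
Reagents that add atoms: none
Why: The mixed pivalic anhydride is attacked by the oxazolidinone at the less hindered carbonyl (CH2-flanked, not tert-butyl-flanked), a standard N-acylation that installs the chiral auxiliary.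

Step 11
Reactants: 17 N-acyl oxazolidinone; 18 3-bromo-2-methylprop-1-ene
Product: 20 methallyl imide, via sodium (Z)-enolate 19 (not isolated)
Conditions: NaHMDS, THF, −78 °C; then 18, −78 → −30 °C
Reagents that add atoms: none
Why: Evans alkylation: the chelated (Z)-sodium enolate is shielded on one face by the benzyl group of the (S)-auxiliary, so the allylic bromide should enter from the other face and set the future benzylic stereocentre under reagent control, overriding the weak bias of the neighbouring quaternary carbon.

Step 12
Reactants: 20 methallyl imide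
Product: 21 isobutyl imide
Conditions: H2 (1 atm), Pd/C, EtOAc, 20 °C
Reagents that add atoms: none
Why: Heterogeneous hydrogenation should saturate the 1,1-disubstituted alkene to the isobutyl group without touching the unactivated cyclopropane, the dioxolanes or the auxiliary.

Step 13
Reactants: 21 isobutyl imide
Product: 23 α-isobutyl acid, via peroxy acid 22 (not isolated)
Conditions: LiOH, H2O2, THF–H2O, 0 °C; then Na2SO3; then 1 M HCl to pH 3, 0 °C
Reagents that add atoms: hydrogen peroxide, OO
Why: Lithium hydroperoxide attacks the exocyclic imide carbonyl (standard auxiliary cleavage), sulfite reduces the peroxy acid, and the hindered α-centre should not epimerise under these weakly basic conditions.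

Step 14
Reactants: 23 α-isobutyl acid
Product: 24 methyl ester
Conditions: MeI, K2CO3, DMF, 20 °C
Reagents that add atoms: iodomethane, CI
Why: SN2 O-methylation of the carboxylate avoids any addition to the shielded carbonyl and is not basic enough to epimerise the α-centre.

Step 15
Reactants: 24 methyl ester
Product: 27 siloxyalkyne, via lithium dibromoenolate 25 (not isolated), via lithium ynolate 26 (not isolated)
Conditions: CH2Br2, LiTMP, THF, −78 °C; then LiHMDS; then n-BuLi, −78 → 20 °C; then TIPSCl, −78 → 0 °C
Reagents that add atoms: dibromomethane, BrCBr; triisopropylsilyl chloride, CC(C)[Si](Cl)(C(C)C)C(C)C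
Why: Kowalski homologation: dibromomethyllithium adds to the ester, the resulting dibromoenolate undergoes bromine–lithium exchange and a carbenoid 1,2-shift in which the α-branched alkyl group migrates with retention to give the ynolate, and the bulky silyl chloride should silylate it on oxygen.

Step 16
Reactants: 28 ethoxyacetylene
Product: 29 3-ethoxycyclobut-2-en-1-one
Conditions: ketene (from pyrolysis of acetone), CH2Cl2, 0 °C
Reagents that add atoms: ketene, C=C=O
Why: Thermal [2+2] cycloaddition of ketene with the electron-rich alkyne joins the ketene carbonyl carbon to the unsubstituted alkyne carbon and gives the vinylogous ester directly.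

Step 17
Reactants: 27 siloxyalkyne; 29 3-ethoxycyclobut-2-en-1-one
Product: 33 silyloxy phenol, via ethoxy vinylketene 30 (not isolated), via vinylcyclobutenone adduct 31 (not isolated), via dienylketene 32 (not isolated)
Conditions: toluene, 110 °C, sealed tube, 29 (1.5 equiv) added slowly
Reagents that add atoms: none
Why: Heat opens 29 by 4π electrocyclic ring opening to vinylketene 30, and a [2+2] cycloaddition joins its carbonyl carbon to the alkyl-bearing alkyne carbon and its α-carbon to the siloxy-bearing alkyne carbon, giving cyclobutenone 31. A second 4π opening gives dienylketene 32, and a thermal (disrotatory) 6π electrocyclisation between the ketene carbon and the CH2 terminus of the ethoxyvinyl group closes the six-membered carbocycle, which tautomerises to the phenol. The closest known reaction type is the Danheiser benzannulation of cyclobutenones with siloxyalkynes. No stereocentre is created: the sp3 ring carbon of the short-lived adduct 31 is lost on aromatisation, and the benzylic centre is a spectator because neither an arene nor a cation ever has to attack that congested carbon. The only selectivity needed is regiochemical and follows from the polarisation of the partners (the ynol ether oxygen makes the remote, alkyl-bearing alkyne carbon nucleophilic, the ketene accepts at its carbonyl carbon), so the alkyl group ends between OH and OSi with OEt para. Slow addition of 29 keeps the ketene concentration low so that it should not acylate the product phenol.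

Step 18
Reactants: 33 silyloxy phenol
Product: 35 resorcinol diketone, via bis-dioxolane resorcinol 34 (not isolated)
Conditions: TBAF, THF, 0 °C; then 2 M HCl, THF, 40 °C
Reagents that add atoms: water, O
Why: Fluoride cleaves the aryl silyl ether, aqueous acid hydrolyses both dioxolanes, and under the same acid C2 should equilibrate by enolisation to the epimer with the cyclopropyl group trans to the bulky aryl-bearing substituent on C3 (cis to the C3 methyl group), which is the configuration of the target.

Step 19
Reactants: 35 resorcinol diketone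
Product: 36 diformyl ethyl ether
Conditions: Cl2CHOMe, TiCl4, CH2Cl2, −78 → 0 °C; then H2O
Reagents that add atoms: dichloromethyl methyl ether, COC(Cl)Cl; water, O
Why: Rieche formylation: the titanium phenoxide directs the chloro(methoxy)methyl cation to the only two free ring positions, each activated by three oxygen substituents, and aqueous work-up releases both aldehydes; the ketones should not react at this temperature.

Step 20
Reactants: 36 diformyl ethyl ether
Product: 37 macrocarpal N
Conditions: BCl3, n-Bu4NI, CH2Cl2, −78 → 0 °C; then H2O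
Reagents that add atoms: none
Why: Boron trichloride chelated between the ethoxy oxygen and a flanking formyl oxygen activates the ethyl group for SN2 attack by iodide (Lewis acid–iodide ether cleavage), which should free the last phenol at 0 °C without harming the ketones, the aldehydes or the cyclopropane.

## Compound list

1 | (+)-2-carene, (1S,6R)-3,7,7-trimethylbicyclo[4.1.0]hept-2-ene | CC1=C[C@H]2[C@@H](CC1)C2(C)C | starting material
2 | keto aldehyde: (1S,3R)-2,2-dimethyl-3-(3-oxobutyl)cyclopropane-1-carbaldehyde (cis) | CC(=O)CC[C@@H]1[C@H](C=O)C1(C)C | intermediate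
3 | iodovinyl ketone: 4-[cis-3-((E)-2-iodoethenyl)-2,2-dimethylcyclopropyl]butan-2-one, ring configuration as in 2 | CC(=O)CC[C@@H]1[C@H](/C=C/I)C1(C)C | intermediate
4 | iodovinyl dioxolane: ethylene ketal of 3 | CC1(OCCO1)CC[C@@H]2[C@H](/C=C/I)C2(C)C | intermediate
5 | (E)-3-methylpent-2-en-4-yn-1-ol | C#C/C(C)=C/CO | starting material
6 | (E)-3-methylpenta-2,4-dien-1-ol | C=C/C(C)=C/CO | intermediate
7 | dienyl vinyl ether: 4 with iodine replaced by the (E)-3-methylpenta-2,4-dienyloxy group (not isolated) | CC1(OCCO1)CC[C@@H]2[C@H](/C=C/OC/C=C(\C)C=C)C2(C)C | intermediate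
8 | divinyl aldehyde: 2-[cis-2,2-dimethyl-3-[2-(2-methyl-1,3-dioxolan-2-yl)ethyl]cyclopropyl]-3-ethenyl-3-methylpent-4-enal | CC1(OCCO1)CC[C@@H]2[C@H]([C@@H](C=O)C(C)(C=C)C=C)C2(C)C | intermediate
9 | vinyl cyclopentanone: 3-ethenyl-3-methylcyclopentan-1-one carrying the cyclopropyl group of 8 at C2, cis to the 3-methyl group | CC1(OCCO1)CC[C@@H]2[C@H]([C@H]3C(=O)CC[C@]3(C)C=C)C2(C)C | intermediate
10 | vinyl bis-dioxolane: ethylene ketal of 9 | CC1(OCCO1)CC[C@@H]2[C@H]([C@H]3C4(OCCO4)CC[C@]3(C)C=C)C2(C)C | intermediate
11 | B-alkyl-9-BBN adduct of 10, boron on the terminal carbon (not isolated) | CC1(OCCO1)CC[C@@H]2[C@H]([C@H]3C4(OCCO4)CC[C@]3(C)CCB5C6CCCC5CCC6)C2(C)C | intermediate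
12 | primary alcohol: 10 with 2-hydroxyethyl in place of ethenyl | CC1(OCCO1)CC[C@@H]2[C@H]([C@H]3C4(OCCO4)CC[C@]3(C)CCO)C2(C)C | intermediate
13 | aldehyde: 12 oxidised to CH2CHO (not isolated) | CC1(OCCO1)CC[C@@H]2[C@H]([C@H]3C4(OCCO4)CC[C@]3(C)CC=O)C2(C)C | intermediate
14 | carboxylic acid: CH2CO2H on the quaternary ring carbon C3 | CC1(OCCO1)CC[C@@H]2[C@H]([C@H]3C4(OCCO4)CC[C@]3(C)CC(=O)O)C2(C)C | intermediate
15 | (S)-4-benzyloxazolidin-2-one | O=C1N[C@@H](Cc2ccccc2)CO1 | starting material
16 | mixed pivalic anhydride of 14 (not isolated) | CC1(OCCO1)CC[C@@H]2[C@H]([C@H]3C4(OCCO4)CC[C@]3(C)CC(=O)OC(=O)C(C)(C)C)C2(C)C | intermediate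
17 | N-acyl oxazolidinone: imide of 14 with 15 | CC1(OCCO1)CC[C@@H]2[C@H]([C@H]3C4(OCCO4)CC[C@]3(C)CC(=O)N5[C@@H](Cc6ccccc6)COC5=O)C2(C)C | intermediate
18 | 3-bromo-2-methylprop-1-ene | C=C(C)CBr | starting material
19 | sodium (Z)-enolate of 17 (not isolated) | CC1(OCCO1)CC[C@@H]2[C@H]([C@H]3C4(OCCO4)CC[C@]3(C)/C=C(\O[Na])N5[C@@H](Cc6ccccc6)COC5=O)C2(C)C | intermediate
20 | methallyl imide: 17 with a 2-methylprop-2-enyl group on the α-carbon, configuration of the target's benzylic carbon | CC1(OCCO1)CC[C@@H]2[C@H]([C@H]3C4(OCCO4)CC[C@]3(C)[C@H](CC(C)=C)C(=O)N5[C@@H](Cc6ccccc6)COC5=O)C2(C)C | intermediate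
21 | isobutyl imide: 20 with the alkene saturated | CC1(OCCO1)CC[C@@H]2[C@H]([C@H]3C4(OCCO4)CC[C@]3(C)[C@H](CC(C)C)C(=O)N5[C@@H](Cc6ccccc6)COC5=O)C2(C)C | intermediate
22 | peroxy acid: C(=O)OOH in place of the imide of 21 (not isolated) | CC1(OCCO1)CC[C@@H]2[C@H]([C@H]3C4(OCCO4)CC[C@]3(C)[C@H](CC(C)C)C(=O)OO)C2(C)C | intermediate
23 | α-isobutyl acid: 4-methylpentanoic acid carrying the bis-dioxolane ring system at C2 | CC1(OCCO1)CC[C@@H]2[C@H]([C@H]3C4(OCCO4)CC[C@]3(C)[C@H](CC(C)C)C(=O)O)C2(C)C | intermediate
24 | methyl ester of 23 | CC1(OCCO1)CC[C@@H]2[C@H]([C@H]3C4(OCCO4)CC[C@]3(C)[C@H](CC(C)C)C(=O)OC)C2(C)C | intermediate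
25 | lithium dibromoenolate: lithium enolate of the dibromomethyl ketone from 24 (not isolated) | CC1(OCCO1)CC[C@@H]2[C@H]([C@H]3C4(OCCO4)CC[C@]3(C)[C@H](CC(C)C)C(O[Li])=C(Br)Br)C2(C)C | intermediate
26 | lithium ynolate (not isolated) | CC1(OCCO1)CC[C@@H]2[C@H]([C@H]3C4(OCCO4)CC[C@]3(C)[C@H](CC(C)C)C#CO[Li])C2(C)C | intermediate
27 | siloxyalkyne: triisopropylsilyl ynol ether of the terpenoid core, both ketones as dioxolanes | CC1(CC[C@@H]2[C@H]([C@H]3C4(OCCO4)CC[C@]3(C)[C@H](CC(C)C)C#CO[Si](C(C)C)(C(C)C)C(C)C)C2(C)C)OCCO1 | intermediate
28 | ethoxyacetylene | CCOC#C | starting material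
29 | 3-ethoxycyclobut-2-en-1-one | CCOC1=CC(=O)C1 | intermediate
30 | ethoxy vinylketene: 3-ethoxybuta-1,3-dien-1-one (not isolated) | C=C(OCC)C=C=O | intermediate
31 | vinylcyclobutenone adduct: 2-alkyl-4-(1-ethoxyethenyl)-3-(triisopropylsiloxy)cyclobut-2-en-1-one, ring C4 uncontrolled (not isolated) | CC1(OCCO1)CC[C@@H]2[C@H]([C@H]3C4(OCCO4)CC[C@]3(C)[C@H](CC(C)C)C5=C(O[Si](C(C)C)(C(C)C)C(C)C)C(C(OCC)=C)C5=O)C2(C)C | intermediate
32 | dienylketene: 2-alkyl-5-ethoxy-3-(triisopropylsiloxy)hexa-1,3,5-trien-1-one (not isolated) | CC1(OCCO1)CC[C@@H]2[C@H]([C@H]3C4(OCCO4)CC[C@]3(C)[C@H](CC(C)C)C(=C=O)/C(O[Si](C(C)C)(C(C)C)C(C)C)=C\C(OCC)=C)C2(C)C | intermediate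
33 | silyloxy phenol: 2-alkyl-5-ethoxy-3-(triisopropylsiloxy)phenol of the bis-dioxolane core | CC1(CC[C@@H]2[C@H]([C@H]3C4(OCCO4)CC[C@]3(C)[C@H](CC(C)C)c5c(O)cc(OCC)cc5O[Si](C(C)C)(C(C)C)C(C)C)C2(C)C)OCCO1 | intermediate
34 | bis-dioxolane resorcinol: 33 without the silyl group (not isolated) | CC1(CC[C@@H]2[C@H]([C@H]3C4(OCCO4)CC[C@]3(C)[C@H](CC(C)C)c5c(O)cc(OCC)cc5O)C2(C)C)OCCO1 | intermediate
35 | resorcinol diketone: 2-alkyl-5-ethoxybenzene-1,3-diol with both ketones free | CC(=O)CC[C@@H]1[C@H]([C@H]2C(=O)CC[C@]2(C)[C@H](CC(C)C)c3c(O)cc(OCC)cc3O)C1(C)C | intermediate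
36 | diformyl ethyl ether: 35 with CHO at both free ring positions | CC(=O)CC[C@@H]1[C@H]([C@H]2C(=O)CC[C@]2(C)[C@H](CC(C)C)c3c(O)c(C=O)c(OCC)c(C=O)c3O)C1(C)C | intermediate
37 | macrocarpal N | CC(=O)CC[C@@H]1[C@H]([C@H]2C(=O)CC[C@]2(C)[C@H](CC(C)C)c2c(O)c(C=O)c(O)c(C=O)c2O)C1(C)C | target

## Step count and risks

Total step count: 20. Longest linear sequence: 18 steps (1–3, 5–15, 17–20); steps 4 and 16 are side branches.

The three steps most likely to fail:

1. Step 17 (key step). The donor-stabilised cyclobutenone 29 may open only slowly. At the temperature it needs, the siloxyalkyne 27, shielded by the neighbouring quaternary carbon, may be lost by silyl migration, or the ketene may dimerise or acylate the product phenol before the [2+2] takes place. Fallback (sets out from 27, returns at 37): the roles of the two partners are exchanged. Ketene gas is added to 27 at 0–20 °C, a [2+2] of an unhindered ketene with a siloxyalkyne, to give the 2-alkyl-3-(triisopropylsiloxy)cyclobutenone F1. Heating F1 with ethoxyacetylene 28 (toluene, 80 °C, sealed tube) runs the same electrocyclic cascade with a small alkyne as ketenophile and should give the isomeric phenol F2, in which the alkyl group lies between OEt and OSi and the free OH is para. Desilylation and ketal hydrolysis as in step 18 give the diol diketone F3, Rieche formylation as in step 19 gives the dialdehyde F4, and BCl3/n-Bu4NI as in step 20 (the ethoxy group still has one formyl neighbour) gives 37.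

2. Step 6. Discrimination between the two vinyl groups may be poor, for example because the two C2 epimers of 8 respond differently to the chiral catalyst, which would give both C3 configurations; decarbonylation may also compete. Fallback (sets out from 8, returns at 9): the ring is closed without any attempt at selection with an achiral cationic catalyst, [Rh(dppe)]BF4 in CH2Cl2, and C2 is then equilibrated with DBU. The two C3-epimeric ketones, which are diastereomers because of the carene-derived cyclopropane, are separated by chromatography; 9 is carried on and the C3-epimeric ketone F5 is set aside, at the cost of about half the material.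

3. Step 15. The carbenoid may add too slowly to the shielded ester carbonyl and decompose first, or base may remove the hydrogen at the benzylic α-carbon and erode its configuration. Fallback (sets out from 24, returns at 27 through 26): the ester is reduced with DIBAL-H at −78 °C to the aldehyde F6, Corey–Fuchs olefination (CBr4, PPh3, Zn) gives the 1,1-dibromoalkene F7, and n-BuLi (2 equiv) converts it by Fritsch–Buttenberg–Wiechell rearrangement into the lithium acetylide F8. Oxidation of the acetylide with lithium tert-butyl peroxide gives the ynolate 26, which TIPSCl silylates on oxygen to 27. All bond formation then occurs at the alkyne terminus, remote from the hindered centre.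

## Further compounds

F1 | step 17 | 2-alkyl-3-(triisopropylsiloxy)cyclobut-2-en-1-one of the bis-dioxolane core | CC1(OCCO1)CC[C@@H]2[C@H]([C@H]3C4(OCCO4)CC[C@]3(C)[C@H](CC(C)C)C5=C(O[Si](C(C)C)(C(C)C)C(C)C)CC5=O)C2(C)C
F2 | step 17 | 4-alkyl-3-ethoxy-5-(triisopropylsiloxy)phenol of the bis-dioxolane core | CC1(OCCO1)CC[C@@H]2[C@H]([C@H]3C4(OCCO4)CC[C@]3(C)[C@H](CC(C)C)c5c(OCC)cc(O)cc5O[Si](C(C)C)(C(C)C)C(C)C)C2(C)C
F3 | step 17 | 4-alkyl-5-ethoxybenzene-1,3-diol with both ketones free | CC(=O)CC[C@@H]1[C@H]([C@H]2C(=O)CC[C@]2(C)[C@H](CC(C)C)c3c(OCC)cc(O)cc3O)C1(C)C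
F4 | step 17 | 5-alkyl-4-ethoxy-2,6-dihydroxybenzene-1,3-dicarbaldehyde with both ketones free | CC(=O)CC[C@@H]1[C@H]([C@H]2C(=O)CC[C@]2(C)[C@H](CC(C)C)c3c(OCC)c(C=O)c(O)c(C=O)c3O)C1(C)C
F5 | step 6 | C3 epimer of vinyl cyclopentanone 9 (C2 as equilibrated) | CC1(OCCO1)CC[C@@H]2[C@H](C3C(=O)CC[C@@]3(C)C=C)C2(C)C
F6 | step 15 | aldehyde from reduction of methyl ester 24 | CC1(OCCO1)CC[C@@H]2[C@H]([C@H]3C4(OCCO4)CC[C@]3(C)[C@H](CC(C)C)C=O)C2(C)C
F7 | step 15 | 1,1-dibromoalkene from F6 | CC1(OCCO1)CC[C@@H]2[C@H]([C@H]3C4(OCCO4)CC[C@]3(C)[C@H](CC(C)C)C=C(Br)Br)C2(C)C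
F8 | step 15 | lithium acetylide from F7 | CC1(OCCO1)CC[C@@H]2[C@H]([C@H]3C4(OCCO4)CC[C@]3(C)[C@H](CC(C)C)C#C[Li])C2(C)C
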